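**Retrosynthetic overview**

1. The target, 1,2-bis(3-bromo-4,5-dihydroxyphenyl)ethane, is taken back to its tetramethyl ether; the four O–CH3 bonds are cleaved last.
2. The strategy rests on the substitution of each benzene ring: Br at C3, O at C4 and O at C5 on three neighbouring carbons, H at C2 and C6, and the CH2CH2 bridge at C1. Cutting each ring at C1–C6 and C2–C3 leaves a four-carbon piece C3(Br)–C4(O)–C5(O)–C6(H) and a two-carbon piece C1–C2.
3. The four-carbon piece is the diene of 2-bromo-3,4-dimethoxythiophene 1,1-dioxide; the two-carbon piece is one C≡CH of hexa-1,5-diyne, whose CH2CH2 is the bridge. Sulfur leaves as SO2.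
4. Both benzene rings are built in one operation, one after the other, each by [4+2] cycloaddition and SO2 loss; the thiophene ring is only a carrier.
5. The dioxide comes from 3,4-dimethoxythiophene by bromination at C2 and oxidation at sulfur.

Key step: step 3

Assumption: the target has no stereocentre and no other element of chirality, so it is a single achiral compound and no enantiocontrol is needed.

**Route**

Step 1
Reactants: 1 3,4-dimethoxythiophene; 2 N-bromosuccinimide
Product: 3 2-bromo-3,4-dimethoxythiophene
Conditions: NBS (1.0 equiv), DMF, −20 → 0 °C, dark; short basic-alumina plug, kept cold and used promptly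
Reagents that add atoms: N-bromosuccinimide (2), O=C1CCC(=O)N1Br
Why: Electrophilic aromatic bromination at an α-position of the electron-rich thiophene; the two α-positions of symmetric 1 are equivalent and the first bromine slows a second substitution, so one equivalent at low temperature should stop at the monobromide.

Step 2
Reactants: 3 2-bromo-3,4-dimethoxythiophene
Product: 5 2-bromo-3,4-dimethoxythiophene 1,1-dioxide, via 2-bromo-3,4-dimethoxythiophene 1-oxide 4 (not isolated)
Conditions: DMDO (2.5 equiv, ca. 0.07 M in acetone), CH2Cl2, −30 → 0 °C; volatiles removed cold in vacuo, residue taken up in PhCl and used at once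
Reagents that add atoms: dimethyldioxirane, CC1(C)OO1
Why: Electrophilic oxygen transfer from the dioxirane to sulfur, twice (thiophene to S-oxide to S,S-dioxide), is a known oxidation of thiophenes; it runs neutral and anhydrous and leaves only acetone, so the non-aromatic sulfone with its C–Br bond and two enol-ether methoxy groups should be usable without chromatography, and its three substituents should slow its [4+2] self-dimerization.

Step 3
Reactants: 5 2-bromo-3,4-dimethoxythiophene 1,1-dioxide (3 equiv); 6 hexa-1,5-diyne (1 equiv)
Product: 10 1,2-bis(3-bromo-4,5-dimethoxyphenyl)ethane, via first sulfonyl-bridged cycloadduct 7 (not isolated), via 4-(3-bromo-4,5-dimethoxyphenyl)but-1-yne 8 (not isolated), via second sulfonyl-bridged cycloadduct 9 (not isolated)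
Conditions: 6, BHT (cat.), PhCl, 120 °C, pressure vessel; 5 in PhCl added by syringe pump over 12 h, then 120 °C, 12 h
Reagents that add atoms: none
Why: Proposed new method: sulfone 5 is a non-aromatic, ring-locked s-cis diene (C2=C3–C4=C5) whose termini are activated by the sulfonyl group, so a concerted [4+2] cycloaddition with one C≡CH of 6 should give the 7-thiabicyclo[2.2.1]hepta-2,5-diene 7,7-dioxide 7, which loses SO2 by cheletropic extrusion to arene 8, and the second alkyne repeats the sequence through 9. The closest known reaction type is the cycloaddition–SO2 extrusion of halogenated and 3,4-dialkyl thiophene 1,1-dioxides with alkynes to give benzenes; a 2-bromo-3,4-dialkoxy dioxide has not been combined with an unactivated terminal alkyne in this way. Each benzene ring closes by intermolecular [4+2] cycloaddition, which forms ring bond C2–C3 (alkyne CH to the C–Br terminus) and ring bond C1–C6 (substituted alkyne carbon to the C–H terminus), and it aromatizes by SO2 loss without an oxidant. No stereocentre is kept: the bridgehead centres of 7 and 9 form as racemates and vanish on extrusion. The step needs regioselectivity, expected on steric grounds because the chain on the alkyne bonds at the unhindered C5–H terminus and so avoids an ortho relation to bromine. It also needs the alkyne to win over [4+2] self-dimerization of 5, which the slow addition of 5 to hot, concentrated alkyne should secure.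

Step 4
Reactants: 10 1,2-bis(3-bromo-4,5-dimethoxyphenyl)ethane
Product: 12 1,2-bis(3-bromo-4,5-dihydroxyphenyl)ethane, via bis(2-bromo-1,3,2-benzodioxaborole) 11 (not isolated)
Conditions: BBr3 (6 equiv), CH2Cl2, −78 °C → rt; then H2O, 0 °C, under argon
Reagents that add atoms: none
Why: Lewis-acid ether cleavage (BBr3 O-demethylation): boron binds each methoxy oxygen, bromide removes the methyl group by SN2 as bromomethane, and water hydrolyses the cyclic catechol bromoboronates; aryl C–Br bonds and the saturated bridge are inert to BBr3.

**Compound list**

1 | 3,4-dimethoxythiophene | COc1cscc1OC | starting material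
2 | N-bromosuccinimide | O=C1CCC(=O)N1Br | starting material
3 | 2-bromo-3,4-dimethoxythiophene | COc1csc(Br)c1OC | intermediate
4 | 2-bromo-3,4-dimethoxythiophene 1-oxide (racemic at sulfur, not isolated) | COC1=CS(=O)C(Br)=C1OC | intermediate
5 | 2-bromo-3,4-dimethoxythiophene 1,1-dioxide | COC1=CS(=O)(=O)C(Br)=C1OC | intermediate
6 | hexa-1,5-diyne | C#CCCC#C | starting material
7 | 1-bromo-5-(but-3-yn-1-yl)-2,3-dimethoxy-7-thiabicyclo[2.2.1]hepta-2,5-diene 7,7-dioxide (racemic, not isolated) | BrC12C(OC)=C(OC)C(C(CCC#C)=C1)S2(=O)=O | intermediate
8 | 4-(3-bromo-4,5-dimethoxyphenyl)but-1-yne (not isolated) | COc1cc(CCC#C)cc(Br)c1OC | intermediate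
9 | 1-bromo-5-[2-(3-bromo-4,5-dimethoxyphenyl)ethyl]-2,3-dimethoxy-7-thiabicyclo[2.2.1]hepta-2,5-diene 7,7-dioxide (racemic, not isolated) | BrC12C(OC)=C(OC)C(C(CCc3cc(Br)c(OC)c(OC)c3)=C1)S2(=O)=O | intermediate
10 | 1,2-bis(3-bromo-4,5-dimethoxyphenyl)ethane | COc1cc(CCc2cc(Br)c(OC)c(OC)c2)cc(Br)c1OC | intermediate
11 | 1,2-bis(2,4-dibromo-1,3,2-benzodioxaborol-6-yl)ethane (not isolated) | BrB1Oc2cc(CCc3cc(Br)c4OB(Br)Oc4c3)cc(Br)c2O1 | intermediate
12 | 1,2-bis(3-bromo-4,5-dihydroxyphenyl)ethane; 5,5'-(ethane-1,2-diyl)bis(3-bromobenzene-1,2-diol) | Oc1cc(CCc2cc(O)c(O)c(Br)c2)cc(Br)c1O | target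

**Count**

Total steps: 4. Longest linear sequence: 4 steps (1 → 3 → 5 → 10 → 12).

**Steps most likely to fail**

Step 3 (proposed new method). The cycloaddition of the donor-substituted dioxide to an unactivated terminal alkyne may be slower than self-dimerization and thermal decay of the dioxide. The two orientations of the alkyne may also be too little differentiated, which would give bridge-ortho-to-bromine isomers. The fallback uses known chemistry only; it sets out from N-bromosuccinimide 2 and comes back to the route at 10. Purchased vanillin F1 is brominated ortho to the phenol with 2 (MeCN, 0 °C → rt) to 5-bromovanillin F2. O-Methylation (MeI, K2CO3, DMF) gives 3-bromo-4,5-dimethoxybenzaldehyde F3. McMurry coupling (TiCl4, Zn, THF, reflux) should give (E)-1,2-bis(3-bromo-4,5-dimethoxyphenyl)ethene F4; any Z isomer converges in the next operation. Diimide reduction of the C=C bond (TsNHNH2, NaOAc, THF/H2O, reflux), which leaves aryl bromides untouched, should then give 10.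

Step 2. Oxygen transfer to sulfur may be outrun by oxidation of the electron-rich ring carbons, because the bromine lowers the nucleophilicity of sulfur, and the transient S-oxide may dimerize before the second oxygen arrives. The fallback reverses the order of oxidation and bromination; it sets out from 1 and comes back at 5. The more nucleophilic sulfur of 1 is oxidized first (DMDO, acetone/CH2Cl2, −30 → 0 °C) to 3,4-dimethoxythiophene 1,1-dioxide F5, which is kept cold. Its push–pull enol ether is then brominated at the sulfonyl-bearing carbon with 2 (MeCN, 0 °C; attack of Br+ at C2, loss of the C2 proton), which should give 5.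

Step 1. Substitution may run on to the 2,5-dibromide, and the HBr traces formed may set off acid-catalysed oligomerization of the electron-rich bromothiophene. The fallback replaces electrophilic substitution by deprotonation and bromine transfer; it sets out from 1 and comes back at 3. Lithiation at C2 (n-BuLi, THF, −78 °C) should give (3,4-dimethoxythiophen-2-yl)lithium F6, which is quenched with 1,2-dibromotetrachloroethane (−78 °C → rt) to give 3 under base-buffered, acid-free conditions with exactly one bromine delivered.

**Further compounds**

F1 | step 3 | vanillin (purchased) | COc1cc(C=O)ccc1O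
F2 | step 3 | 5-bromovanillin (3-bromo-4-hydroxy-5-methoxybenzaldehyde) | COc1cc(C=O)cc(Br)c1O
F3 | step 3 | 3-bromo-4,5-dimethoxybenzaldehyde | COc1cc(C=O)cc(Br)c1OC
F4 | step 3 | (E)-1,2-bis(3-bromo-4,5-dimethoxyphenyl)ethene | COc1cc(/C=C/c2cc(Br)c(OC)c(OC)c2)cc(Br)c1OC
F5 | step 2 | 3,4-dimethoxythiophene 1,1-dioxide | COC1=CS(=O)(=O)C=C1OC
F6 | step 1 | (3,4-dimethoxythiophen-2-yl)lithium | [Li]c1scc(OC)c1OC
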